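(The readings were computed for an exercise; scatter was added.)

A steady constant across two runs tempts one to hold [nucleophile] at its charge, yet [nucleophile] was never read.

all flasks: electrophile 0.28 M
- eta: nucleophile 0.98 equiv; run made earlier
- theta: nucleophile 3.1 equiv; run made earlier
- north: nucleophile 2.40 equiv; time 25 min
- north-west: nucleophile 4.80 equiv; time 25 min
- north-east: nucleophile 1.20 equiv; time 25 min

| run | time / min | electrophile / % | target / % |
|---|---|---|---|
| eta | 2.00 | 94.7 | 2.1 |
| eta | 4.00 | 88.7 | 2.9 |
| eta | 6.00 | 81.5 | 2.4 |
| eta | 8.00 | 77.5 | 2.0 |
| eta | 10.0 | 73.5 | 1.7 |
| eta | 12.0 | 68.3 | 1.8 |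
| theta | 2.00 | 82.2 | 7.7 |
| theta | 4.00 | 67.7 | 8.9 |
| theta | 6.00 | 54.5 | 7.4 |
| theta | 8.00 | 44.0 | 8.1 |
| theta | 10.0 | 36.9 | 7.3 |
| theta | 12.0 | 30.5 | 7.3 |

(each reading ± 0.5 percentage points)

1. part of the electrophile that has reacted at the end, north
2. part of the electrophile that has reacted at the end, north-west
3. part of the electrophile that has reacted at the end, north-east
4. what raising the equivalents of nucleophile from its lowest to its highest value here does to the part of the electrophile that has reacted (changes below 5 percentage points count as none) (it rises / it falls / no change)



The loss constant κ is the first-order constant of the electrophile divided by the charged [nucleophile]. The last theta reading gives κ = 0.114 M⁻¹ min⁻¹, and the last eta reading gives 0.116 M⁻¹ min⁻¹.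

Version one is the pseudo-first-order flask, with [nucleophile] held at its charge:

north-east 61.6%, north 85.3%, north-west 97.8%

Version two charges one nucleophile for each electrophile lost. Refitted to the same theta reading, its constant is 0.132 M⁻¹ min⁻¹:

north-east 55.0%, north 82.0%, north-west 97.6%

The comparison drifts. By the end of version two, the rate per electrophile stands at 0.542 of its start in north-east but 0.797 in north-west. The cost in nucleophile per electrophile lost is unread, so this reckoning gives north-east as a range, from 55.0% at a cost of one to 61.6% at a cost of zero, and leans to neither end.

The forecast gives 85.3%, 97.9% and 61.7%, and says it rises, reasoning that “the nucleophile seems not to be depleted”. For north-east it stands higher than version two.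

The flask gives 82.6%, 97.3% and 56.4%, and it rises.

    electrophile + target → side product (k = 2.20 M⁻¹ min⁻¹)
    nucleophile + acid set free ⇌ protonated nucleophile, settled at all times (K = 100 M⁻¹)
    nucleophile + acid set free ⇌ idle adduct, settled at all times (K = 1.50 M⁻¹)
    electrophile + nucleophile → acid set free + target (k = 0.0770 M⁻¹ min⁻¹)
    target → over-reaction product (k = 0.0470 min⁻¹)

North-east landed between the versions. By 25.0 min its electrophile had fallen to 44% while target stood at 1.93% and side product, each holding two electrophile, reached 51.6%. Its free nucleophile fell to 50% of charge, with 0.0799 M standing as protonated nucleophile, which makes 1.06 equivalents of free nucleophile lost per electrophile lost.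

The neighbour is north-west at 0.070 M electrophile, with the same charged [nucleophile] as north-east but 4.80 equiv. κ gives 61.6%. The flask gives 59.7%, with 84% of its nucleophile left.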